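**Strategy.** Numbering is that of the 1,2-dihydronaphthalene (ring A: catechol ring; ring B: dihydro ring; C1 carries the pyranone, C2 the acid, C3 the methyl ester). Ring B is opened at the C8a–C1 bond. The target then becomes an (E,E)-2,3-bis(arylidene)succinate in which C1 is the β-carbon of the C2 acrylate and C8a is the ring A carbon para to the C6 oxygen. A confined chiral Brønsted acid closes ring B in one operation by 6-endo Friedel–Crafts attack of C8a on C1, setting C1 and, through protonation, trans C2. The precursor comes from a Stobbe condensation, which already separates the C3 methyl ester from the C2 carboxyl, and an aldol condensation with a 4-formyl-2-pyranone-6-carboxylate.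

Key step: step 7

Remark on the chemistry: the facial preference of the chiral acid in step 7 cannot be predicted with confidence; the catalyst antipode that leads to the (1R,2S) series is to be chosen by trial, both antipodes being accessible from (R)- or (S)-BINOL.

**Step 1**
Reactants: 1 ethyl 3-methylbut-2-enoate; 2 diethyl oxalate
Product: 4 4-methyl-2-oxo-2H-pyran-6-carboxylic acid, via potassium dienolate 3 (not isolated)
Conditions: KOEt, EtOH/Et2O, 0 °C to rt; then conc. aq. HCl, reflux
Reagents that add atoms: water O
Why: Deprotonation of 1 at a γ-methyl group and acylation by 2 (vinylogous Claisen condensation) gives 3, and in hot aqueous acid the enol oxygen lactonizes onto the ester carbonyl while the remaining ester is hydrolysed, the classical oxalate route to 2-pyranone-6-carboxylic acids.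

**Step 2**
Reactants: 4 4-methyl-2-oxo-2H-pyran-6-carboxylic acid
Product: 5 benzyl 4-methyl-2-oxo-2H-pyran-6-carboxylate
Conditions: BnBr, KHCO3, DMF, rt
Reagents that add atoms: benzyl bromide BrCc1ccccc1
Why: SN2 O-alkylation of the carboxylate under a base too weak to open the pyranone ring.

**Step 3**
Reactants: 5 benzyl 4-methyl-2-oxo-2H-pyran-6-carboxylate
Product: 6 benzyl 4-formyl-2-oxo-2H-pyran-6-carboxylate
Conditions: SeO2, 1,4-dioxane, reflux
Reagents that add atoms: selenium dioxide O=[Se]=O
Why: The 4-methyl group is vinylogously α to the lactone carbonyl and should be oxidized to the aldehyde by ene reaction and [2,3]-sigmatropic shift (Riley oxidation), as known for 4-methylcoumarins.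

**Step 4**
Reactants: 7 3,4-bis(benzyloxy)benzaldehyde; 8 dimethyl succinate
Product: 10 (3E)-4-[3,4-bis(benzyloxy)phenyl]-3-(methoxycarbonyl)but-3-enoic acid, via paraconate lactone 9 (not isolated)
Conditions: NaOMe, MeOH, reflux; then aq. HCl
Reagents that add atoms: none
Why: Stobbe condensation: the succinate enolate adds to 7, the alkoxide closes lactone 9 on the distal ester and E1cB opening should give the E half-ester (aryl trans to CO2Me), with the methyl ester on the future C3 and the free acid on the future C2 carboxyl.

**Step 5**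
Reactants: 10 (3E)-4-[3,4-bis(benzyloxy)phenyl]-3-(methoxycarbonyl)but-3-enoic acid
Product: 11 4-benzyl 1-methyl (2E)-2-[3,4-bis(benzyloxy)benzylidene]butanedioate
Conditions: BnBr, KHCO3, DMF, rt
Reagents that add atoms: benzyl bromide BrCc1ccccc1
Why: SN2 esterification of the carboxylate; KHCO3 is too weak to shift the double bond out of conjugation with the arene.

**Step 6**
Reactants: 11 4-benzyl 1-methyl (2E)-2-[3,4-bis(benzyloxy)benzylidene]butanedioate; 6 benzyl 4-formyl-2-oxo-2H-pyran-6-carboxylate
Product: 14 4-benzyl 1-methyl (2E,3E)-2-[3,4-bis(benzyloxy)benzylidene]-3-({6-[(benzyloxy)carbonyl]-2-oxo-2H-pyran-4-yl}methylidene)butanedioate, via lithium aldolate 12 (not isolated), via mesylate 13 (not isolated)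
Conditions: LiN(iPr)2, THF, −78 °C; 6; then MsCl, −78 to 0 °C; then DBU, 0 °C to rt
Reagents that add atoms: none
Why: The lithium enolate formed α to the benzyl ester should add to the aldehyde of 6 faster than to the pyranone (aldol addition), the aldolate is trapped as mesylate before it can lactonize onto the methyl ester, and E1cB elimination should give the thermodynamically favoured E alkene (overall an aldol condensation).

**Step 7**
Reactants: 14 4-benzyl 1-methyl (2E,3E)-2-[3,4-bis(benzyloxy)benzylidene]-3-({6-[(benzyloxy)carbonyl]-2-oxo-2H-pyran-4-yl}methylidene)butanedioate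
Product: 15 2-benzyl 3-methyl (1R,2S)-6,7-bis(benzyloxy)-1-{6-[(benzyloxy)carbonyl]-2-oxo-2H-pyran-4-yl}-1,2-dihydronaphthalene-2,3-dicarboxylate
Conditions: chiral imidodiphosphorimidate (IDPi) Brønsted acid with 3,3'-diaryl-BINOL backbones and N-triflyl groups (5 mol%), CHCl3, 0 to 40 °C
Reagents that add atoms: none
Why: Proposed new method: the confined chiral acid protonates the carbonyl of the C2 benzyl ester of 14, which turns C1 (the β-carbon that carries the pyranone) into the terminus of a hydroxyallyl cation; C8a of ring A attacks it and loss of the C8a proton restores the arene. The closest known reactions are the triflic acid-mediated cyclization of 2,3-bis(benzylidene)succinates to trans-1-aryl-1,2-dihydronaphthalene-2,3-dicarboxylates (racemic) and the asymmetric Nazarov cyclizations and intramolecular hydroarylations catalysed by imidodiphosphorimidate acids, in which the chiral counter-anion selects the sense of closure of a protonated substrate. The ring closed is ring B, by 6-endo-trig Friedel–Crafts conjugate addition, formally a cationic closure of the C8a=C4a/C4=C3/C2=C1 triene. C1 is set by the catalyst anion, which ion-pairs with the protonated ester and should let only one of the two helical s-cis conformers of the diene reach the transition state. C2 is set when the resulting ketene hemiacetal is protonated, and equilibration through this enol under the acidic conditions should leave the more stable trans isomer with C3=C4 conjugated to ring A. The step needs ring A and not the pyranone to act as nucleophile (only the dialkoxyarene is electron-rich), C8a and not C5 to attack (para activation by the C6 oxygen, less hindrance), and attack at C1 and not C2 (C1 is the acrylate β-carbon; attack at C2 would need a quaternary centre next to a carbonyl).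

**Step 8**
Reactants: 15 2-benzyl 3-methyl (1R,2S)-6,7-bis(benzyloxy)-1-{6-[(benzyloxy)carbonyl]-2-oxo-2H-pyran-4-yl}-1,2-dihydronaphthalene-2,3-dicarboxylate
Product: 16 (1R,2S)-1-(6-carboxy-2-oxo-2H-pyran-4-yl)-6,7-dihydroxy-3-(methoxycarbonyl)-1,2-dihydronaphthalene-2-carboxylic acid
Conditions: BCl3, C6HMe5, CH2Cl2, −78 to 0 °C; then H2O
Reagents that add atoms: none
Why: Lewis acid-mediated debenzylation with pentamethylbenzene as cation scavenger should cleave both aryl benzyl ethers and both benzyl esters, while the conjugated methyl ester, the pyranone, the C3=C4 bond and both stereocentres (no base, low temperature) are left untouched.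

**Compound list**
1 | ethyl 3-methylbut-2-enoate | CCOC(=O)C=C(C)C | starting material
2 | diethyl oxalate | CCOC(=O)C(=O)OCC | starting material
3 | potassium 1,6-diethoxy-4-methyl-1,6-dioxohexa-2,4-dien-2-olate (geometric isomers) | CCOC(=O)C([O-])=CC(C)=CC(=O)OCC.[K+] | intermediate
4 | 4-methyl-2-oxo-2H-pyran-6-carboxylic acid | Cc1cc(=O)oc(C(=O)O)c1 | intermediate
5 | benzyl 4-methyl-2-oxo-2H-pyran-6-carboxylate | Cc1cc(=O)oc(C(=O)OCc2ccccc2)c1 | intermediate
6 | benzyl 4-formyl-2-oxo-2H-pyran-6-carboxylate | O=Cc1cc(=O)oc(C(=O)OCc2ccccc2)c1 | intermediate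
7 | 3,4-bis(benzyloxy)benzaldehyde | O=Cc1ccc(OCc2ccccc2)c(OCc2ccccc2)c1 | starting material
8 | dimethyl succinate | COC(=O)CCC(=O)OC | starting material
9 | methyl 2-[3,4-bis(benzyloxy)phenyl]-5-oxooxolane-3-carboxylate (mixture of diastereomers) | COC(=O)C1CC(=O)OC1c1ccc(OCc2ccccc2)c(OCc2ccccc2)c1 | intermediate
10 | (3E)-4-[3,4-bis(benzyloxy)phenyl]-3-(methoxycarbonyl)but-3-enoic acid | COC(=O)/C(CC(=O)O)=C/c1ccc(OCc2ccccc2)c(OCc2ccccc2)c1 | intermediate
11 | 4-benzyl 1-methyl (2E)-2-[3,4-bis(benzyloxy)benzylidene]butanedioate | COC(=O)/C(CC(=O)OCc1ccccc1)=C/c1ccc(OCc2ccccc2)c(OCc2ccccc2)c1 | intermediate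
12 | lithium alkoxide of 4-benzyl 1-methyl (2E)-2-[3,4-bis(benzyloxy)benzylidene]-3-[{6-[(benzyloxy)carbonyl]-2-oxo-2H-pyran-4-yl}(hydroxy)methyl]butanedioate (mixture of diastereomers) | [Li+].COC(=O)/C(=C/c1ccc(OCc2ccccc2)c(OCc2ccccc2)c1)C(C(=O)OCc1ccccc1)C([O-])c1cc(=O)oc(C(=O)OCc2ccccc2)c1 | intermediate
13 | 4-benzyl 1-methyl (2E)-2-[3,4-bis(benzyloxy)benzylidene]-3-[{6-[(benzyloxy)carbonyl]-2-oxo-2H-pyran-4-yl}(methanesulfonyloxy)methyl]butanedioate (mixture of diastereomers) | COC(=O)/C(=C/c1ccc(OCc2ccccc2)c(OCc2ccccc2)c1)C(C(=O)OCc1ccccc1)C(OS(C)(=O)=O)c1cc(=O)oc(C(=O)OCc2ccccc2)c1 | intermediate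
14 | 4-benzyl 1-methyl (2E,3E)-2-[3,4-bis(benzyloxy)benzylidene]-3-({6-[(benzyloxy)carbonyl]-2-oxo-2H-pyran-4-yl}methylidene)butanedioate (in each alkene the ring is trans to the ester on the same double bond) | COC(=O)/C(=C/c1ccc(OCc2ccccc2)c(OCc2ccccc2)c1)C(\C(=O)OCc1ccccc1)=C/c1cc(=O)oc(C(=O)OCc2ccccc2)c1 | intermediate
15 | 2-benzyl 3-methyl (1R,2S)-6,7-bis(benzyloxy)-1-{6-[(benzyloxy)carbonyl]-2-oxo-2H-pyran-4-yl}-1,2-dihydronaphthalene-2,3-dicarboxylate (1,2-trans) | COC(=O)C1=Cc2cc(OCc3ccccc3)c(OCc3ccccc3)cc2[C@@H](c2cc(C(=O)OCc3ccccc3)oc(=O)c2)[C@@H]1C(=O)OCc1ccccc1 | intermediate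
16 | (1R,2S)-1-(6-carboxy-2-oxo-2H-pyran-4-yl)-6,7-dihydroxy-3-(methoxycarbonyl)-1,2-dihydronaphthalene-2-carboxylic acid (1,2-trans) | COC(=O)C1=Cc2cc(O)c(O)cc2[C@@H](c2cc(C(=O)O)oc(=O)c2)[C@@H]1C(=O)O | target

Total step count: 8. Longest linear sequence: 6 steps (steps 1, 2, 3, 6, 7, 8).

**Steps most likely to fail**

Step 7 carries the label and is the riskiest. The chiral acid may be too weak to activate an acrylate whose β-carbon bears the electron-poor pyranone, the protonated benzyl ester may ionize before ring closure, or the two helical conformers may be discriminated poorly, so that conversion or enantioselectivity stays low. The fallback uses known chemistry and sets out from 14. The achiral strong-acid cyclization established for 2,3-bis(arylidene)succinates (TfOH or catalytic HNTf2, CH2Cl2, −40 to 0 °C) should give the racemic trans triester, that is 15 together with its mirror image 2-benzyl 3-methyl (1S,2R)-6,7-bis(benzyloxy)-1-{6-[(benzyloxy)carbonyl]-2-oxo-2H-pyran-4-yl}-1,2-dihydronaphthalene-2,3-dicarboxylate F1. Preparative chromatography on a chiral stationary phase (SFC) then separates the enantiomers, and the route is rejoined at 15.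

Step 6 may suffer from retro-aldol cleavage, from lactonization of the aldolate onto the methyl ester (which would scramble the ester pattern), or from attack of the enolate or DBU on the pyranone. The fallback replaces the aldol condensation by an olefination and sets out from 11. Enolate formation with LiN(iPr)2, C-phosphinylation with ClP(OEt)2 and oxidation with H2O2 should give 4-benzyl 1-methyl (2Z)-2-[3,4-bis(benzyloxy)benzylidene]-3-(diethoxyphosphoryl)butanedioate F2. Horner–Wadsworth–Emmons reaction of F2 with 6 under LiCl/DBU in MeCN, mild enough for the pyranone, comes back to the route at 14.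

Step 3 may over-oxidize the aldehyde to the acid or degrade the pyranone ring at reflux. The fallback sets out from 5. Condensation of the acidic 4-methyl group with tert-butoxybis(dimethylamino)methane should give benzyl 4-[(E)-2-(dimethylamino)ethenyl]-2-oxo-2H-pyran-6-carboxylate F3, and cleavage of the enamine double bond with NaIO4 in aqueous THF returns to the route at 6.

**Further compounds**
F1 | step 7 | 2-benzyl 3-methyl (1S,2R)-6,7-bis(benzyloxy)-1-{6-[(benzyloxy)carbonyl]-2-oxo-2H-pyran-4-yl}-1,2-dihydronaphthalene-2,3-dicarboxylate | COC(=O)C1=Cc2cc(OCc3ccccc3)c(OCc3ccccc3)cc2[C@H](c2cc(C(=O)OCc3ccccc3)oc(=O)c2)[C@H]1C(=O)OCc1ccccc1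
F2 | step 6 | 4-benzyl 1-methyl (2Z)-2-[3,4-bis(benzyloxy)benzylidene]-3-(diethoxyphosphoryl)butanedioate | COC(=O)/C(=C/c1ccc(OCc2ccccc2)c(OCc2ccccc2)c1)C(C(=O)OCc1ccccc1)P(=O)(OCC)OCC
F3 | step 3 | benzyl 4-[(E)-2-(dimethylamino)ethenyl]-2-oxo-2H-pyran-6-carboxylate | CN(C)/C=C/c1cc(=O)oc(C(=O)OCc2ccccc2)c1
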